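At 8.0 h Sunday's flask is to be read, though it has been followed to 2.50 h. In it the single-handed X meets the mirror images Z and D, giving G from Z and J from D.

common to all: Z 12 mM; D 12 mM
- Sunday's: X 2.5 equiv (fed, over 4.0 h); the very flask that is asked about, followed so far
- Monday's: X 1.7 equiv (fed, over 4.0 h); run made earlier
- flask: X 2.50 equiv (fed, over 4.0 h); time 8.0 h

| run | time / h | G / % | J / % |
|---|---|---|---|
| Sunday's | 0.500 | 0.2 | 0.6 |
| Sunday's | 1.00 | 0.8 | 0.3 |
| Sunday's | 1.33 | 1.9 | 1.5 |
| Sunday's | 2.00 | 5.3 | 1.9 |
| Sunday's | 2.50 | 7.6 | 2.9 |
| Monday's | 0.417 | 0.2 | 0.5 |
| Monday's | 0.833 | 0.3 | 0.4 |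
| Monday's | 1.50 | 2.4 | 0.5 |
| Monday's | 3.00 | 7.5 | 2.4 |
| Monday's | 6.00 | 17.3 | 8.4 |

(each reading ± 0.5 percentage points)

- G and J together, in percent of the Z and D charged together, at 8.0 h
- excess of G over J in the product at 8.0 h
- whether the exchange between Z and D keeps pace with the reaction: how far the product's excess at 8.0 h gets from its value without exchange to its value with instant exchange (above 80% keeps pace, below 20% hardly takes part, else lags behind)

- X is single-handed; Z and D are mirror images of each other, charged as a racemate, each of them at the stated concentration
- candidate steps: X + Z -> G; X + D -> J; Z <-> D; G <-> J; 2 X -> E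
- an excess is the difference of the two amounts in percent of their sum
- an excess is below zero if the other one leads
- the handed part of X does not stay in what it makes, so the products of the two hands are mirror images too

The reckoning here starts from the end state. G and J are mirror images, so their exchange, if it runs, ends at an excess of zero, and the question is how fast the excess goes there. Product freshly made from equal Z and D carries an excess set by the selectivity factor, the ratio of the rate constants of Z and D with X. Sunday's readings at 2.00 h and 2.50 h, pooled with Monday's at 3.00 h and taken here as fresh product, put that excess at 47.8%. Monday's reading at 6.00 h shows less, 34.6%.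

Suppose X rises linearly during the feed and then holds. Monday's product is then on average 2.17 h old at that reading. Z and D were not measured, so their staying equal is an assumption here. With it, the fall belongs to G ⇌ J, and the readings give 4.65 h as the excess half-life, the time in which product of one age loses half its excess. On the same supposition Sunday's product will be on average 3.11 h old at the asked time, so its excess should be 30.1%.

The forecast gives 44% of product, an excess of 32%, and an exchange between Z and D that hardly takes part: “Fast exchange would hold the ratio near s, so exchange looks negligible.” On that point the forecast parts from the reckoning here, which takes Z and D as staying equal.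

Sunday's flask gives 42.2% of product and an excess of 32.1%, and its exchange between Z and D keeps pace, getting 96% of the way.

    X + Z → G (k = 0.00210 M⁻¹ s⁻¹)
    X + D → J (k = 7.50 × 10⁻⁴ M⁻¹ s⁻¹)
    Z ⇌ D (k = 8.20 × 10⁻⁴ s⁻¹)
    G ⇌ J (k = 1.40 × 10⁻⁵ s⁻¹)
    2 X → E (k = 7.80 × 10⁻⁴ M⁻¹ s⁻¹)

In Sunday's flask at 8.00 h, Z goes into G at 0.028 of the forward rate at which it passes into D, and Z and D stand at 28.8% and 29.1% of the two charged together.

The same flask with 6.20 equiv of X has the same feed time and reading time, so on the same supposition the excess half-life gives it 30.1% again. That flask computes to 30.2% at 67.6% of product.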